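**Plan**

- Feature: with the ring numbered C1 (C=O), C2 (C–CH3), C3 (=CH), C4 (CH–OH), C5 (CH–geranylgeranyl), C6 (CH2), the oxygens on C1 and C4 stand 1,4 across the C2=C3 alkene. That is the pattern left when the C1–O–C4 bridge of a 1-silyloxy-7-oxabicyclo[2.2.1]hept-2-ene opens, and such a bicycle is the [4+2] adduct of a 3-methyl-2-silyloxyfuran.
- Retrosynthesis: a carboxyl group is put back on C6 and the oxygen bridge is re-closed, then C4–C5 and C1–C6 are cut together ([4+2]) to the silyloxyfuran and an E-enoyl imide. Last, the bond between the enoyl β-carbon side chain and C1 of the geranylgeranyl unit is cut (Stille).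
- Forward: the C20 chain is joined to a stannylacryloyl imide first, the silyloxyfuran is made from the butenolide, and the cycloaddition then closes the only carbocycle (ring A) under the oxygen bridge. Imide hydrolysis followed by fluoride opening with loss of CO2 ends the route.
- Stereochemistry: C4 and C5 are both set in the cycloaddition. The E-alkene and the endo imide place the chain exo, on the side of the bridge oxygen, which becomes the cis C4-OH/C5-chain pair. The absolute sense comes from the bis(oxazoline) ligand on copper, and the chain alkenes are taken over unchanged from (E,E,E)-geranylgeraniol.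

Key step: step 6

Remark: the face assigned to the (S,S) ligand rests on the square-planar chelate model for enoyl imides; should the opposite sense be found, the (R,R) ligand would be used.

Ring positions C1–C6 below are those of the target as defined in the plan. (S,S)-t-Bu-box is 2,2'-(propane-2,2-diyl)bis[(4S)-4-tert-butyl-4,5-dihydro-1,3-oxazole]; the catalyst [Cu((S,S)-t-Bu-box)](SbF6)2 is prepared beforehand from CuCl2, the ligand and AgSbF6.

**Route**

Step 1
Reactants: 1 ethyl (E)-3-(tributylstannyl)acrylate
Product: 2 (E)-3-(tributylstannyl)acrylic acid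
Conditions: LiOH, THF/H2O (3:1), rt; 1 M HCl to pH 3, 0 °C
Reagents that add atoms: lithium hydroxide, [Li+].[OH-]
Why: Ester saponification; the electron-poor vinyl–tin bond should tolerate hydroxide and a brief cold acidification, and the E geometry is not touched.

Step 2
Reactants: 2 (E)-3-(tributylstannyl)acrylic acid; 3 oxazolidin-2-one
Product: 5 3-[(2E)-3-(tributylstannyl)prop-2-enoyl]-1,3-oxazolidin-2-one, via mixed pivalic anhydride 4 (not isolated)
Conditions: PivCl, Et3N, THF, −20 °C; then LiCl, 3, −20 °C to rt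
Reagents that add atoms: none
Why: N-acylation of the oxazolidinone through a mixed anhydride under LiCl/Et3N activation; the nitrogen attacks the less hindered acryloyl carbonyl and the vinylstannane is a spectator.

Step 3
Reactants: 6 (2E,6E,10E)-geranylgeraniol
Product: 7 (2E,6E,10E)-1-bromo-3,7,11,15-tetramethylhexadeca-2,6,10,14-tetraene (geranylgeranyl bromide)
Conditions: CBr4, PPh3, CH2Cl2, 0 °C
Reagents that add atoms: tetrabromomethane, BrC(Br)(Br)Br
Why: Appel bromination of a primary allylic alcohol; direct SN2 displacement of the oxyphosphonium group under cold neutral conditions should keep the 2E geometry and avoid allylic transposition, and the bromide is used at once.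

Step 4
Reactants: 5 3-[(2E)-3-(tributylstannyl)prop-2-enoyl]-1,3-oxazolidin-2-one; 7 geranylgeranyl bromide
Product: 8 3-[(2E,5E,9E,13E)-6,10,14,18-tetramethylnonadeca-2,5,9,13,17-pentaenoyl]-1,3-oxazolidin-2-one
Conditions: Pd2(dba)3 (2.5 mol%), AsPh3 (10 mol%), THF, 50 °C
Reagents that add atoms: none
Why: Stille coupling of an allylic bromide with a vinylstannane; oxidative addition to zerovalent palladium gives a π-allyl complex of divalent palladium, and transmetalation with reductive elimination at the less substituted allyl terminus forms the skipped diene with both alkene geometries retained, without base that could move the 1,4-diene into conjugation.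

Step 5
Reactants: 9 3-methylfuran-2(5H)-one
Product: 10 3-methyl-2-[(triisopropylsilyl)oxy]furan
Conditions: TIPSOTf, Et3N, CH2Cl2, 0 °C
Reagents that add atoms: triisopropylsilyl trifluoromethanesulfonate, CC(C)[Si](OS(=O)(=O)C(F)(F)F)(C(C)C)C(C)C
Why: Soft enolisation and O-silylation of a butenolide; the silyl triflate activates the carbonyl oxygen, Et3N removes the γ-proton and the aromatic 2-silyloxyfuran results, to be distilled and used fresh.

Step 6
Reactants: 8 3-[(2E,5E,9E,13E)-6,10,14,18-tetramethylnonadeca-2,5,9,13,17-pentaenoyl]-1,3-oxazolidin-2-one; 10 3-methyl-2-[(triisopropylsilyl)oxy]furan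
Product: 11 3-{[(1S,2S,3S,4S)-6-methyl-3-[(2E,6E,10E)-3,7,11,15-tetramethylhexadeca-2,6,10,14-tetraen-1-yl]-1-[(triisopropylsilyl)oxy]-7-oxabicyclo[2.2.1]hept-5-en-2-yl]carbonyl}-1,3-oxazolidin-2-one (chain exo on C5 and imide endo on C6 in target numbering)
Conditions: [Cu((S,S)-t-Bu-box)](SbF6)2 (10 mol%), 4 Å MS, CH2Cl2, −78 °C; Et3N quench at −78 °C, cold filtration through Et3N-treated silica
Reagents that add atoms: none
Why: Proposed new method: the imide, chelated s-cis to square-planar divalent copper, is attacked at its β-carbon (C5) by the free α-carbon of the furan (C4), and the copper-bound enolate carbon (C6) then closes on the silyloxy-oxocarbenium carbon (C1) before silicon can migrate, either as a concerted asynchronous [4+2] or as a Michael/aldol pair ending in the same adduct. The nearest known reactions are the Cu(SbF6)2/t-Bu-box cycloaddition of furan itself with acryloyl oxazolidinone and thermal Diels–Alder reactions of 2-silyloxyfurans with strongly activated dienophiles, whereas silyloxyfuran/enoyl imide pairs normally end as the vinylogous Mukaiyama–Michael butenolide. The six-membered carbocycle C1–C6 closes suprafacially across the two furan α-carbons (in the stepwise picture a 6-exo-trig attack of the enolate on the oxocarbenium ion), and the furan oxygen remains as the C1–O–C4 bridge. C5 and C6 are trans because the E-alkene adds suprafacially, C1 and C4 are tied together by the bridge, the C4/C5 relation (chain exo, syn to the bridge oxygen) follows from the endo placement of the chelated imide, and the absolute sense follows from the tert-butyl group of the (S,S) ligand, which covers one face of the enoyl unit so that the furan adds to the Re face of C6. Three selectivities are needed: regiochemistry, secured by the silyloxy donor that makes the unsubstituted α-carbon the nucleophilic end; endo and facial selectivity, secured by chelate and ligand; and ring closure ahead of silyl transfer, for which the bulky triisopropylsilyl group, the non-nucleophilic SbF6 counter-ion, the absence of protic additives, −78 °C and the cold amine quench are chosen.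

Step 7
Reactants: 11 the cycloadduct imide
Product: 13 (1S,2S,3S,4S)-6-methyl-3-[(2E,6E,10E)-3,7,11,15-tetramethylhexadeca-2,6,10,14-tetraen-1-yl]-1-[(triisopropylsilyl)oxy]-7-oxabicyclo[2.2.1]hept-5-ene-2-carboxylic acid, via percarboxylic acid 12 (not isolated)
Conditions: LiOH, H2O2 (30% aq.), THF/H2O (3:1), 0 °C; Na2SO3 (aq.); AcOH to pH 5, cold extraction
Reagents that add atoms: hydrogen peroxide, OO
Why: Hydroperoxide cleavage of an N-acyl oxazolidinone; LiOOH attacks the exocyclic carbonyl selectively even when it is hindered, the isolated alkenes and the silyl ketal are inert to cold basic peroxide, and the hydrolysis is placed before the bridge opening so that no enone is present to be epoxidised.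

Step 8
Reactants: 13 the bicyclic carboxylic acid
Product: 15 (4S,5S)-4-hydroxy-2-methyl-5-[(2E,6E,10E)-3,7,11,15-tetramethylhexadeca-2,6,10,14-tetraen-1-yl]cyclohex-2-en-1-one (CNP0283987.1), via hydroxy keto acid 14 (not isolated)
Conditions: TBAF, AcOH (1:1), THF, 0 °C; then 40 °C
Reagents that add atoms: none
Why: Fluoride desilylation of the bridgehead silyl ketal gives a hemiketal alkoxide that collapses to the C1 ketone and the C4 hydroxyl, and the β-keto acid so formed loses CO2 through the usual cyclic transition state (β-keto acid decarboxylation) in a buffered, nearly neutral medium; C4 and C5 are not involved, so the cis relation from step 6 should be kept.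

**Compound list**

1 | ethyl (E)-3-(tributylstannyl)acrylate | CCCC[Sn](CCCC)(CCCC)/C=C/C(=O)OCC | starting material
2 | (E)-3-(tributylstannyl)acrylic acid | CCCC[Sn](CCCC)(CCCC)/C=C/C(=O)O | intermediate
3 | oxazolidin-2-one | O=C1NCCO1 | starting material
4 | (E)-3-(tributylstannyl)acrylic pivalic anhydride | CCCC[Sn](CCCC)(CCCC)/C=C/C(=O)OC(=O)C(C)(C)C | intermediate
5 | 3-[(2E)-3-(tributylstannyl)prop-2-enoyl]-1,3-oxazolidin-2-one | CCCC[Sn](CCCC)(CCCC)/C=C/C(=O)N1CCOC1=O | intermediate
6 | (2E,6E,10E)-geranylgeraniol | CC(C)=CCC/C(C)=C/CC/C(C)=C/CC/C(C)=C/CO | starting material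
7 | (2E,6E,10E)-geranylgeranyl bromide | CC(C)=CCC/C(C)=C/CC/C(C)=C/CC/C(C)=C/CBr | intermediate
8 | 3-[(2E,5E,9E,13E)-6,10,14,18-tetramethylnonadeca-2,5,9,13,17-pentaenoyl]-1,3-oxazolidin-2-one | CC(C)=CCC/C(C)=C/CC/C(C)=C/CC/C(C)=C/C/C=C/C(=O)N1CCOC1=O | intermediate
9 | 3-methylfuran-2(5H)-one | CC1=CCOC1=O | starting material
10 | 3-methyl-2-[(triisopropylsilyl)oxy]furan | Cc1ccoc1O[Si](C(C)C)(C(C)C)C(C)C | intermediate
11 | 3-{[(1S,2S,3S,4S)-6-methyl-3-geranylgeranyl-1-[(triisopropylsilyl)oxy]-7-oxabicyclo[2.2.1]hept-5-en-2-yl]carbonyl}-1,3-oxazolidin-2-one | CC(C)=CCC/C(C)=C/CC/C(C)=C/CC/C(C)=C/C[C@@H]1[C@H]2C=C(C)[C@](O[Si](C(C)C)(C(C)C)C(C)C)(O2)[C@H]1C(=O)N3CCOC3=O | intermediate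
12 | (1S,2S,3S,4S)-6-methyl-3-geranylgeranyl-1-[(triisopropylsilyl)oxy]-7-oxabicyclo[2.2.1]hept-5-ene-2-carboperoxoic acid | CC(C)=CCC/C(C)=C/CC/C(C)=C/CC/C(C)=C/C[C@@H]1[C@H]2C=C(C)[C@](O[Si](C(C)C)(C(C)C)C(C)C)(O2)[C@H]1C(=O)OO | intermediate
13 | (1S,2S,3S,4S)-6-methyl-3-geranylgeranyl-1-[(triisopropylsilyl)oxy]-7-oxabicyclo[2.2.1]hept-5-ene-2-carboxylic acid | CC(C)=CCC/C(C)=C/CC/C(C)=C/CC/C(C)=C/C[C@@H]1[C@H]2C=C(C)[C@](O[Si](C(C)C)(C(C)C)C(C)C)(O2)[C@H]1C(=O)O | intermediate
14 | (1S,5S,6S)-5-hydroxy-3-methyl-2-oxo-6-geranylgeranylcyclohex-3-ene-1-carboxylic acid | CC(C)=CCC/C(C)=C/CC/C(C)=C/CC/C(C)=C/C[C@H]1[C@H](C(=O)O)C(=O)C(C)=C[C@H]1O | intermediate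
15 | (4S,5S)-4-hydroxy-2-methyl-5-[(2E,6E,10E)-3,7,11,15-tetramethylhexadeca-2,6,10,14-tetraen-1-yl]cyclohex-2-en-1-one | CC(C)=CCC/C(C)=C/CC/C(C)=C/CC/C(C)=C/C[C@H]1CC(=O)C(C)=C[C@H]1O | target

**Count and risks**

Total steps: 8. Longest linear sequence: 6 steps (steps 1, 2, 4, 6, 7, 8).

Step 6. The reaction may stop after the conjugate addition, because silicon can pass to the enolate faster than the ring closes. The C1–C6 bond of the adduct may also re-open under the Lewis acid, on warming or on silica.
Fallback, setting out from 8 and 10 and coming back at 14: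
- The same pair would be run under established vinylogous Mukaiyama–Michael conditions ([Cu((S,S)-t-Bu-box)](SbF6)2, (CF3)2CHOH as silyl acceptor, CH2Cl2, −78 °C). This should form C4–C5 with the same approach topology and give 3-[(3S,5E,9E,13E)-6,10,14,18-tetramethyl-3-[(2S)-4-methyl-5-oxo-2,5-dihydrofuran-2-yl]nonadeca-5,9,13,17-tetraenoyl]-1,3-oxazolidin-2-one F1.
- Alcoholysis of the imide with allyl alcohol under Yb(OTf)3 catalysis should give the corresponding allyl ester, prop-2-en-1-yl (3S,5E,9E,13E)-6,10,14,18-tetramethyl-3-[(2S)-4-methyl-5-oxo-2,5-dihydrofuran-2-yl]nonadeca-5,9,13,17-tetraenoate F2.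
- A Dieckmann-type closure of the ester enolate onto the lactone carbonyl would then form C1–C6 and release the C4 hydroxyl. TiCl4 and Bu3N in CH2Cl2 at −78 °C are preferred to an amide base so as to spare the acidic C4–H of the butenolide. The product would be prop-2-en-1-yl (1S,5S,6S)-5-hydroxy-3-methyl-2-oxo-6-geranylgeranylcyclohex-3-ene-1-carboxylate F3.
- Deallylation with Pd(PPh3)4 and morpholine in THF would deliver the keto acid 14, which loses CO2 as in step 8.

Step 8. Water may be lost from the γ-hydroxy enone, or from the dienol that forms during decarboxylation, which leads to aromatisation. Fluoride basicity may also isomerise the hydroxy enone.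
Fallback, setting out from 13 and coming back at 15: the carboxyl group would be removed reductively while the bridge is still closed.
- Acid 13 would be coupled with N-hydroxypyridine-2-thione (DCC, cat. DMAP, CH2Cl2, 0 °C, dark) to the Barton ester, 2-thioxopyridin-1(2H)-yl (1S,2S,3S,4S)-6-methyl-3-geranylgeranyl-1-[(triisopropylsilyl)oxy]-7-oxabicyclo[2.2.1]hept-5-ene-2-carboxylate F4.
- Visible-light photolysis with t-BuSH in benzene (Barton reductive decarboxylation, the thiol serving as a fast hydrogen donor) should give triisopropyl{[(1S,4S,5S)-2-methyl-5-geranylgeranyl-7-oxabicyclo[2.2.1]hept-2-en-1-yl]oxy}silane F5.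
- Buffered TBAF/AcOH in THF at 0 °C would then open the silyl ketal of F5 directly to 15, with no keto acid or dienol on the way.

Step 7. Hydrolysis at the hindered exocyclic carbonyl may be slow, so that attack on the ring carbonyl of the oxazolidinone competes. The bridge may also open by β-elimination in the aqueous base or by acid during work-up.
Fallback, setting out from 11 and coming back at 13:
- Non-aqueous exchange with lithium allyloxide (allyl alcohol, n-BuLi, THF, −20 °C) should give prop-2-en-1-yl (1S,2S,3S,4S)-6-methyl-3-geranylgeranyl-1-[(triisopropylsilyl)oxy]-7-oxabicyclo[2.2.1]hept-5-ene-2-carboxylate F6.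
- Neutral deallylation with Pd(PPh3)4 and morpholine in THF at rt would then release acid 13 without aqueous base or peroxide.

Further compounds
F1 | step 6 | 3-[(3S,5E,9E,13E)-6,10,14,18-tetramethyl-3-[(2S)-4-methyl-5-oxo-2,5-dihydrofuran-2-yl]nonadeca-5,9,13,17-tetraenoyl]-1,3-oxazolidin-2-one | CC(C)=CCC/C(C)=C/CC/C(C)=C/CC/C(C)=C/C[C@@H](CC(=O)N1CCOC1=O)[C@@H]2OC(=O)C(C)=C2
F2 | step 6 | prop-2-en-1-yl (3S,5E,9E,13E)-6,10,14,18-tetramethyl-3-[(2S)-4-methyl-5-oxo-2,5-dihydrofuran-2-yl]nonadeca-5,9,13,17-tetraenoate | CC(C)=CCC/C(C)=C/CC/C(C)=C/CC/C(C)=C/C[C@@H](CC(=O)OCC=C)[C@@H]1OC(=O)C(C)=C1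
F3 | step 6 | prop-2-en-1-yl (1S,5S,6S)-5-hydroxy-3-methyl-2-oxo-6-geranylgeranylcyclohex-3-ene-1-carboxylate | CC(C)=CCC/C(C)=C/CC/C(C)=C/CC/C(C)=C/C[C@H]1[C@H](C(=O)OCC=C)C(=O)C(C)=C[C@H]1O
F4 | step 8 | 2-thioxopyridin-1(2H)-yl (1S,2S,3S,4S)-6-methyl-3-geranylgeranyl-1-[(triisopropylsilyl)oxy]-7-oxabicyclo[2.2.1]hept-5-ene-2-carboxylate | CC(C)=CCC/C(C)=C/CC/C(C)=C/CC/C(C)=C/C[C@@H]1[C@H]2C=C(C)[C@](O[Si](C(C)C)(C(C)C)C(C)C)(O2)[C@H]1C(=O)ON3C=CC=CC3=S
F5 | step 8 | triisopropyl{[(1S,4S,5S)-2-methyl-5-geranylgeranyl-7-oxabicyclo[2.2.1]hept-2-en-1-yl]oxy}silane | CC(C)=CCC/C(C)=C/CC/C(C)=C/CC/C(C)=C/C[C@@H]1[C@H]2C=C(C)[C@](O[Si](C(C)C)(C(C)C)C(C)C)(O2)C1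
F6 | step 7 | prop-2-en-1-yl (1S,2S,3S,4S)-6-methyl-3-geranylgeranyl-1-[(triisopropylsilyl)oxy]-7-oxabicyclo[2.2.1]hept-5-ene-2-carboxylate | CC(C)=CCC/C(C)=C/CC/C(C)=C/CC/C(C)=C/C[C@@H]1[C@H]2C=C(C)[C@](O[Si](C(C)C)(C(C)C)C(C)C)(O2)[C@H]1C(=O)OCC=C
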